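## Structural features

The target is a bicyclic triterpenoid: a decalin (ring A = C1–C5 and C10, ring B = C5–C10) that carries on C9 a thirteen-carbon chain, C11–C12 followed by three E-trisubstituted alkenes and a terminal allylic acetate. Ring A holds the C3 ketone beside the quaternary C4 (gem-dimethyl), and the rings are cis-fused: the C10 methyl and H5 lie on the same face, called β here. Four stereocentres stand in a row around ring B (C5, C10, C9, C8) with the configuration 5S,8R,9R,10S. C9 has its chain β, and C8 is a tertiary carbinol with CH3 β and OH α, so the C8 oxygen and the C9 chain are trans. Sensitive groups are the tertiary C8 alcohol (dehydration), the allylic acetate (ionisation, acyl cleavage), the 1,5-triene (acid-induced cyclisation or isomerisation) and the ketone with its enolisable C2. The difficulty is ring B and not the chain. The other chair pair would drive one C4 methyl into ring B, so the cis-decalin is confined to the chair pair with C1 axial on ring B; this makes the α face concave, and the target has its C8 oxygen on that face, trans-diaxial to the C9 chain. A peracid would be expected to attack a C8=C9 alkene from the open β face, syn to the C10 methyl, and so give the wrong C8 epimer. The C8 oxygen is therefore brought in by anti addition and the C9 hydrogen by delivery from that oxygen. The key step exploits the ring A array C3(=O)–C4(CH3)2–C5(H) cis to C10(CH3): a vinyl carbinol on a 3,3-dimethylbicyclo[2.2.2]octenone sets this array free by a [3,3] shift, together with a C8=C9 enoate whose ester carbon becomes C11.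

## Logic of the disconnections

33 ⇒ 32. The ester C–O bond at the chain terminus is cut first. The acetate could not pass the carbanion and dissolving-metal steps, so it goes on last. The forward step only has to tell a primary allylic hydroxyl from a hindered tertiary one.

32 ⇒ 31. The C3 dioxolane and the silyl ether are put back. One acid step removes both, so two protecting groups cost one operation. The forward step must spare the C8 alcohol and the triene.

31 ⇒ 30 ⇒ 22 + 28. The C11–C12 bond is cut and a C11–S bond is added back. C11 hangs on the most hindered ring carbon, so it is made the nucleophile (sulfonyl carbanion) and C12 the allylic electrophile. The cut separates the stereochemically dense bicycle from a chain whose alkene geometry all comes from 23. The forward steps need a dianion beside a free tertiary OH, SN2 without allylic transposition, and a reductive C–S cleavage that leaves the alkenes alone.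

28 ⇒ 27 ⇒ 26 ⇒ 25 ⇒ 24 ⇒ 23. The C–Br, O–Si, terminal C–O and O-acyl bonds of the chain are removed in turn. Doing the allylic oxidation on the cheap fifteen-carbon unit keeps the least efficient step off the main line. The demand is site selectivity for the terminal E methyl.

22 ⇒ 21. The C9–H bond (and one C11–H bond) is cut, which gives a C9=C11 alkene. The C8 hydroxyl can deliver hydrogen to its own face, and this gives the trans relation of O8 and C11 that steric approach would not give. The forward step needs a catalyst that binds a hindered tertiary OH.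

21 ⇒ 19. The C8–O bond is cut and the alkene returned to C8=C9. Anti addition lets the large electrophile use the open β face while the small nucleophile enters from the concave face; the sulfonyl group then makes the elimination unambiguous. The demand is opening at C8 and not C9, in the trans-diaxial sense.

19 ⇒ 17 ⇒ 16 ⇒ 15. The C11–S bond, the oxidation level of C11 and the ketal C–O bonds are retraced. These functional-group changes prepare C11 to serve three times: as the acidic site for the elimination, as the neighbour of the hydride-accepting carbon, and as the carbanion. The ketal has to survive every step up to 31.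

15 ⇒ 12 (key). The C1–C10 bond is cut and C3–C8 restored. This removes ring A and the quaternary C10 at once and turns the cis-fusion problem into a bridged bicycle whose two bridgeheads fix everything. The forward step demands the vinyl group syn to the C9=C10 bridge and a single enantiomer.

12 ⇒ 10 + 11. The C2–C3 bond is cut. The carbinol centre is traced to a ketone with two different faces. The addition must come from the alkene side and must ignore the ester.

10 ⇒ 9 ⇒ 8 ⇒ 6 + 7. After the formal step back to 9, the C–S bond is restored and the two σ bonds C5–C6 and C7–C8 of the ethano bridge are cut. This reveals a planar, achiral dienone. The cycloaddition needs a 2π partner that matches an electron-poor diene and whose auxiliary group can be removed without touching ketone or enoate. The resolution must deliver the (1R,4S) series.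

6 ⇒ 4 ⇒ 3 ⇒ 2 ⇒ 1. One C4–CH3 bond is cut to re-aromatise, then the ester O–CH3, the aryl C–O and the aryl C–Br bonds. All ring carbons, three methyls and C11 come from 1. The demand lies in the dearomatising step: C- against O-methylation, and the ortho carbon away from the ester.

## Other disconnections considered

Alternative 1: The cut removes ring B across C5–C6 and C9–C10. In the forward sense enal A1 (ring A with the ketal, the gem-dimethyl group and CHO on C10 as a latent methyl) would add diene A2 under a chiral Lewis acid or iminium catalyst to give adduct A3.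
- In its favour: one step would create ring B, the cis ring fusion (suprafacial addition to the ring A alkene) and the cis relation of C9 and C10 (endo mode of an E diene). Absolute control would come from the catalyst instead of a resolution, and C9 would be set by the cycloaddition geometry and not by a later reduction. On both counts it is the better plan. The two-carbon stub at C9 of A3 is at least the equal of the C11 ester of 15.
- Against it here: A1 is an α-branched cyclohexenecarbaldehyde with a neopentyl β carbon, a very unreactive dienophile class, and it must form a quaternary centre next to C4. A2 is only a moderate diene, so forcing conditions and loss of enantioselectivity are to be feared. After the key step the CHO must be reduced to CH3. The C7=C8 alkene of A3 must be hydrated with oxygen on the concave face, for which A3 offers no device like the sulfone and bromohydrin of the chosen route. C12–C13 must be made by an sp3–sp2 coupling with a separately built vinyl partner.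
- Comparison: mechanistically it is a concerted [4+2] addition of known type, but its selectivities are preferences, whereas the intramolecular sigmatropic shift of the chosen plan has no geometric alternative. In step count the two should be similar, alternative 1 being shorter before its key step and longer after it.

Alternative 2: The cut is C5–C10 and C8–C9. Triene A4 (Z enal as dienophile, dienyl acetate as diene, linked through C1–C4) would close rings A and B at once and give A5 after equilibration of C9.
- In its favour: it has the highest gain in complexity per step of the four plans. The tertiary C8 oxygen arrives with its methyl in the cycloaddition, so the concave-face oxygenation that costs the chosen route two carefully argued steps is avoided; this is a clear advantage.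
- Against it: the dienophile is a β,β-disubstituted enal, and the diene terminus C8 is fully substituted with a Z methyl that disfavours the s-cis conformer, so both partners are poor. The cis ring fusion needs one of two competing folding modes of the tether. A Lewis acid strong enough to activate the enal may isomerise it, which would scramble C9 and C10, or ionise the enol acetate. Epimerising C9 of a β-acetoxy aldehyde invites loss of acetate. The C6=C7 alkene must be removed.
- Comparison: if the cycloaddition went as drawn, the route would be shorter than the chosen one and would leave C11 as an aldehyde, equal in value to the ester of 15. Each of its selectivity elements is a preference, however, whereas the oxy-Cope rearrangement is stereospecific.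

Alternative 3: The cut is the C10–CH3 bond and C9–C11. Enone A6 would take a methyl group from Me2CuLi at C10, and the resulting enolate would be allylated at C9 to give A7.
- In its favour: cuprate addition to a ring-fusion enone with trapping of the regiodefined enolate is one of the best precedented ways to a cis-fused angular-methyl decalone. The C8 ketone of A7 can later take a methyl nucleophile from the convex face, which is the most secure way to the axial C8 carbinol. On the C8 stereocentre this plan is better than the chosen one.
- Against it: C10 of A6 lies next to C5 with the gem-dimethyl carbon behind it, a congested β position for a cuprate. The allylation must occur cis to the new methyl and stop at mono-alkylation. C3 is carried as a silyl ether, which adds a stereocentre and later a deprotection and an oxidation. The allyl group supplies C11–C13, but its terminal alkene must be turned into the E-trisubstituted C13=C14 alkene. A6 itself needs an enantioselective annulation that fixes C5.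
- Comparison: it is a polar, stepwise sequence under steric control, against a concerted shift under geometric control. It offers the better C8 logic but a worse chain handle, and it is expected to be longer because of the oxidation-level changes at C3 and the multi-stage chain extension.

Key step: step 9

Remarks on the chemistry (before the steps):
- Decalin compounds are described with the target locants (C1–C10, C11 on C9; β = face of the C10 methyl). In the bicyclo[2.2.2]octenes, target C3, C4, C5, C6, C7, C8, C9, C10 correspond to C6, C5, C4, C8, C7, C1, C2, C3.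
- Assumption: the cis C5/C10 fusion (5S) of the target is intended, and all face arguments for ring B rest on the chair pair with C1 axial.
- The precursor (1R,4S,6S) and the rearranged product (4aS,8aS) were checked against the target (5S,10S) and agree. What changes is the way the C8 oxygen is introduced: anti addition in place of a peracid.
- Compounds 8 and 9 are racemic and written without stereodescriptors. The alkene geometry of 21 and the C11 configuration of 30 are left open because both elements disappear later.
- Species made by one reagent and consumed by a second in the same flask are numbered; metal alkoxides that are only protonated on work-up are not.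

## Route

Step 1
Reactants: 1 2,4,6-trimethylbenzoic acid
Product: 2 3-bromo-2,4,6-trimethylbenzoic acid
Conditions: Br2 (1.05 equiv), AcOH, rt, dark
Reagents that add atoms: bromine, BrBr
Why: Electrophilic aromatic bromination; the two free ring positions are equivalent and activated by three methyl groups, so one isomer should form, and one equivalent of bromine limits dibromination.

Step 2
Reactants: 2 3-bromo-2,4,6-trimethylbenzoic acid
Product: 3 3-hydroxy-2,4,6-trimethylbenzoic acid
Conditions: Pd2(dba)3 (2 mol %), 2-di-tert-butylphosphino-2',4',6'-triisopropylbiphenyl (8 mol %), KOH (4 equiv), 1,4-dioxane–H2O, 100 °C; then aq. HCl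
Reagents that add atoms: potassium hydroxide, [K+].[OH-]
Why: Palladium-catalysed hydroxylation of an aryl bromide (C–O cross-coupling); the bulky biaryl phosphine tolerates the two ortho methyl groups and the carboxylate is a spectator.

Step 3
Reactants: 3 3-hydroxy-2,4,6-trimethylbenzoic acid
Product: 4 methyl 3-hydroxy-2,4,6-trimethylbenzoate
Conditions: MeI (1.2 equiv), KHCO3, DMF, rt
Reagents that add atoms: iodomethane, CI
Why: Carboxylate O-alkylation (SN2 on MeI), which does not depend on access to the flanked carbonyl carbon; bicarbonate deprotonates the acid but not the phenol.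

Step 4
Reactants: 4 methyl 3-hydroxy-2,4,6-trimethylbenzoate
Product: 6 methyl 2,4,4,6-tetramethyl-3-oxocyclohexa-1,5-diene-1-carboxylate, via lithium phenoxide 5 (not isolated)
Conditions: n-BuLi (1.0 equiv), toluene, 0 °C; then MeI (5 equiv), 90 °C, sealed tube
Reagents that add atoms: iodomethane, CI
Why: Alkylative dearomatisation of a 2,6-disubstituted phenoxide; the tight lithium ion pair in toluene shields oxygen and steers the soft electrophile to an ortho carbon, and C4 should be preferred to C2, which is buttressed by the ester. The gem-dimethyl product cannot re-aromatise.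

Step 5
Reactants: 6 methyl 2,4,4,6-tetramethyl-3-oxocyclohexa-1,5-diene-1-carboxylate; 7 phenyl vinyl sulfide
Product: 8 rac-methyl 1,3,5,5-tetramethyl-6-oxo-7-(phenylsulfanyl)bicyclo[2.2.2]oct-2-ene-2-carboxylate (used as the mixture of regio- and endo/exo isomers)
Conditions: 7 (5 equiv, neat), BHT (cat.), 130 °C, sealed tube
Reagents that add atoms: none
Why: Inverse-electron-demand Diels–Alder reaction of a 2,4-cyclohexadienone (bonding at C2 and C5 of 6) with an electron-rich ethylene equivalent; ketone and ester lower the diene LUMO and the substitution pattern blocks dienone dimerisation. The isomer composition does not matter because sulfur is removed next.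

Step 6
Reactants: 8 rac-methyl 1,3,5,5-tetramethyl-6-oxo-7-(phenylsulfanyl)bicyclo[2.2.2]oct-2-ene-2-carboxylate
Product: 9 rac-methyl 1,3,5,5-tetramethyl-6-oxobicyclo[2.2.2]oct-2-ene-2-carboxylate
Conditions: Raney Ni (W-2), acetone, reflux
Reagents that add atoms: none
Why: Raney nickel hydrogenolysis of the C–S bond; the tetrasubstituted enoate and the hindered, non-enolisable ketone should not be reduced with acetone as moderating solvent, and all isomers of 8 converge on one compound.

Step 7
Reactants: 9 rac-methyl 1,3,5,5-tetramethyl-6-oxobicyclo[2.2.2]oct-2-ene-2-carboxylate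
Product: 10 methyl (1R,4S)-1,3,5,5-tetramethyl-6-oxobicyclo[2.2.2]oct-2-ene-2-carboxylate
Conditions: preparative SFC on amylose tris(3,5-dimethylphenylcarbamate), CO2–MeOH
Reagents that add atoms: none
Why: Resolution by chromatography on a chiral stationary phase; the rigid keto ester has no epimerisable centre, so the (1R,4S) enantiomer is configurationally stable, and its bridgehead C4 (target C5) later dictates C10.

Step 8
Reactants: 10 methyl (1R,4S)-1,3,5,5-tetramethyl-6-oxobicyclo[2.2.2]oct-2-ene-2-carboxylate; 11 vinylmagnesium bromide
Product: 12 methyl (1R,4S,6S)-6-ethenyl-6-hydroxy-1,3,5,5-tetramethylbicyclo[2.2.2]oct-2-ene-2-carboxylate (vinyl syn to the C2=C3 bridge)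
Conditions: CeCl3 (anhydrous, 3 equiv), 11 (3 equiv), THF, −78 °C; then 10, −78 → 0 °C; then H2O
Reagents that add atoms: none
Why: 1,2-Addition of a vinylcerium reagent to a hindered ketone without α-hydrogens; attack should come from the side of the alkene bridge, not past the hydrogens of the ethano bridge, which places vinyl syn to the alkene and creates the 6S carbinol. The flanked conjugated ester is not attacked at low temperature.

Step 9
Reactants: 12 methyl (1R,4S,6S)-6-ethenyl-6-hydroxy-1,3,5,5-tetramethylbicyclo[2.2.2]oct-2-ene-2-carboxylate
Product: 15 methyl (4aS,8aS)-2,5,5,8a-tetramethyl-6-oxo-3,4,4a,5,6,7,8,8a-octahydronaphthalene-1-carboxylate (cis-fused 3-oxo-Δ8-octalin-9-carboxylate in target locants), via potassium alkoxide 13 (not isolated), via potassium enolate 14 (not isolated)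
Conditions: KN(SiMe3)2 (1.1 equiv), 18-crown-6 (1.2 equiv), THF, 0 → 50 °C; then AcOH, −78 °C
Reagents that add atoms: none
Why: Deprotonation gives alkoxide 13, whose oxyanion weakens the adjacent C3–C8 bond; a concerted suprafacial [3,3] shift of the 3-oxido-1,5-diene C1=C2–C3(O−)–C8–C9=C10 then breaks C3–C8 and forms C1–C10 through the boat array imposed by the bicycle, and enolate 14 is protonated at C2. The closest known reaction type is the anionic oxy-Cope rearrangement of 2-vinylbicyclo[2.2.2]oct-5-en-2-ols to cis-fused octalones. Ring A, six-membered, is closed by the sigmatropic bond formation itself and not by an ionic cyclisation: the vinyl terminus bonds to C10 on the face turned toward the C3–C4 bridge. The one new stereocentre, quaternary C10, is controlled by the bridgehead C5, because C1 and C4 must end on the same side of ring B, so the C10 methyl and H5 are cis (4aS,8aS). The step needs the [3,3] path and not a [1,3] shift or fragmentation to an enone and an allyl anion; the syn vinyl group from step 8, the rigid boat geometry, the gain of an enolate with relief of the bridged framework, and the fact that C10 is the β carbon of the enoate secure this. The ester is safe because the base is non-nucleophilic and 12 has no other acidic hydrogen, and only a slight excess of base is used so that 15 is not deprotonated at its γ position.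

Step 10
Reactants: 15 methyl (4aS,8aS)-2,5,5,8a-tetramethyl-6-oxo-3,4,4a,5,6,7,8,8a-octahydronaphthalene-1-carboxylate
Product: 16 methyl 3,3-ethylenedioxy-4,4,8,10-tetramethyl-Δ8-octalin-9-carboxylate (5β-H; 10β-CH3)
Conditions: HOCH2CH2OH (5 equiv), p-TsOH·H2O (5 mol %), toluene, reflux, Dean–Stark trap
Reagents that add atoms: ethylene glycol, OCCO
Why: Acid-catalysed ketalisation with azeotropic removal of water protects the C3 ketone against hydride and organolithium reagents; the conjugated ester does not react and no stereocentre is touched.

Step 11
Reactants: 16 methyl 3,3-ethylenedioxy-4,4,8,10-tetramethyl-Δ8-octalin-9-carboxylate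
Product: 17 [3,3-ethylenedioxy-4,4,8,10-tetramethyl-Δ8-octalin-9-yl]methanol (5β-H; 10β-CH3)
Conditions: i-Bu2AlH (3 equiv), CH2Cl2, −78 → 0 °C; then aq. potassium sodium tartrate
Reagents that add atoms: none
Why: Hydride reduction of the ester to the primary allylic alcohol (C11–OH); the tetrasubstituted alkene and the ketal are inert.

Step 12
Reactants: 17 [3,3-ethylenedioxy-4,4,8,10-tetramethyl-Δ8-octalin-9-yl]methanol
Product: 19 3,3-ethylenedioxy-4,4,8,10-tetramethyl-9-[(phenylsulfonyl)methyl]-Δ8-octalin (5β-H; 10β-CH3), via allylic bromide 18 (not isolated)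
Conditions: PPh3, CBr4, CH2Cl2, 0 °C; then PhSO2Na, n-Bu4NI (cat.), DMF, rt
Reagents that add atoms: sodium benzenesulfinate, [Na+].[O-]S(=O)c1ccccc1
Why: Appel bromination followed in the same flask by S-alkylation of the sulfinate (SN2 at the primary allylic carbon); the primary sulfone with the tetrasubstituted alkene is also the thermodynamically preferred allylic isomer.

Step 13
Reactants: 19 3,3-ethylenedioxy-4,4,8,10-tetramethyl-9-[(phenylsulfonyl)methyl]-Δ8-octalin
Product: 21 3,3-ethylenedioxy-8α-hydroxy-4,4,8β,10β-tetramethyl-9-[(phenylsulfonyl)methylidene]-cis-decalin (5β-H; alkene geometry undefined), via bromohydrin 20 (not isolated)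
Conditions: NBS (1.1 equiv), THF–H2O, 0 °C, dark; then DBU (3 equiv), rt
Reagents that add atoms: water, O
Why: Bromohydrin formation followed by dehydrobromination of a β-bromo sulfone. Axial C1 screens the α face, so the bromonium ion should form on the β face, and water should open it anti and trans-diaxially at C8, the tertiary carbon remote from the sulfonylmethyl group, which puts OH on the α side where a peracid would have put oxygen on the β side. DBU then removes a sulfonyl-activated C11 hydrogen anti to the C9 bromide (C8 and C10 carry no hydrogen), leaving C8 fixed.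

Step 14
Reactants: 21 3,3-ethylenedioxy-8α-hydroxy-4,4,8β,10β-tetramethyl-9-[(phenylsulfonyl)methylidene]-cis-decalin
Product: 22 3,3-ethylenedioxy-8α-hydroxy-4,4,8β,10β-tetramethyl-9β-[(phenylsulfonyl)methyl]-cis-decalin (5β-H; 9α-H)
Conditions: [Ir(cod)(PCy3)(py)]PF6 (10 mol %), H2 (4 bar), CH2Cl2, rt
Reagents that add atoms: none
Why: Hydroxyl-directed homogeneous hydrogenation; the cationic iridium centre binds the axial C8 hydroxyl and the neighbouring exocyclic alkene and delivers hydrogen to the α face, so H9 ends cis to the C8 oxygen and C11 β. Ketal and sulfone are inert.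

Step 15
Reactants: 23 (2E,6E)-farnesol
Product: 24 (2E,6E)-farnesyl acetate
Conditions: Ac2O, pyridine, DMAP (cat.), CH2Cl2, 0 °C → rt
Reagents that add atoms: acetic anhydride, CC(=O)OC(C)=O
Why: Acylation protects C1 and deactivates the 2,3-alkene toward the allylic oxidation that follows.

Step 16
Reactants: 24 (2E,6E)-farnesyl acetate
Product: 25 (2E,6E,10E)-12-hydroxy-3,7,11-trimethyldodeca-2,6,10-trien-1-yl acetate
Conditions: SeO2 (10 mol %), t-BuOOH (3 equiv), salicylic acid (10 mol %), CH2Cl2, rt
Reagents that add atoms: tert-butyl hydroperoxide, CC(C)(C)OO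
Why: SeO2-catalysed allylic oxidation (ene reaction, then [2,3] shift) selects the E methyl of the terminal, most electron-rich alkene and gives the E allylic alcohol.

Step 17
Reactants: 25 (2E,6E,10E)-12-hydroxy-3,7,11-trimethyldodeca-2,6,10-trien-1-yl acetate
Product: 26 (2E,6E,10E)-12-[(tert-butyldimethylsilyl)oxy]-3,7,11-trimethyldodeca-2,6,10-trien-1-yl acetate
Conditions: TBSCl, imidazole, DMF, rt
Reagents that add atoms: tert-butyldimethylsilyl chloride, CC(C)(C)[Si](C)(C)Cl
Why: Silylation of the primary allylic alcohol gives a group that withstands the carbanion and the sodium amalgam and leaves with the ketal in acid.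

Step 18
Reactants: 26 (2E,6E,10E)-12-[(tert-butyldimethylsilyl)oxy]-3,7,11-trimethyldodeca-2,6,10-trien-1-yl acetate
Product: 27 (2E,6E,10E)-12-[(tert-butyldimethylsilyl)oxy]-3,7,11-trimethyldodeca-2,6,10-trien-1-ol
Conditions: K2CO3 (cat.), MeOH, rt
Reagents that add atoms: none
Why: Base-catalysed transesterification removes the acetate; the silyl ether is stable to methanolic carbonate.

Step 19
Reactants: 27 (2E,6E,10E)-12-[(tert-butyldimethylsilyl)oxy]-3,7,11-trimethyldodeca-2,6,10-trien-1-ol
Product: 28 [(2E,6E,10E)-12-bromo-2,6,10-trimethyldodeca-2,6,10-trien-1-yl]oxy(tert-butyl)dimethylsilane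
Conditions: CBr4, PPh3, CH2Cl2, 0 °C
Reagents that add atoms: carbon tetrabromide, BrC(Br)(Br)Br
Why: Appel reaction converts the primary allylic alcohol into the bromide under neutral conditions, without allylic transposition or loss of alkene geometry; the bromide is used at once.

Step 20
Reactants: 22 3,3-ethylenedioxy-8α-hydroxy-4,4,8β,10β-tetramethyl-9β-[(phenylsulfonyl)methyl]-cis-decalin; 28 [(2E,6E,10E)-12-bromo-2,6,10-trimethyldodeca-2,6,10-trien-1-yl]oxy(tert-butyl)dimethylsilane
Product: 30 3,3-ethylenedioxy-8α-hydroxy-9β-[(3E,7E,11E)-13-(tert-butyldimethylsilyloxy)-4,8,12-trimethyl-1-(phenylsulfonyl)trideca-3,7,11-trienyl]-4,4,8β,10β-tetramethyl-cis-decalin (5β-H; C11 epimers), via dilithio derivative 29 (not isolated)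
Conditions: n-BuLi (2.2 equiv), THF–DMPU, −78 °C; then 28 (1.2 equiv), −78 → −30 °C; then H2O
Reagents that add atoms: none
Why: Alkylation of an α-sulfonyl carbanion (Julia-type sulfone coupling); two equivalents of base give the alkoxide carbanion, which displaces the primary allylic bromide by SN2 and forms C11–C12. The new C11 centre is of no consequence.

Step 21
Reactants: 30 3,3-ethylenedioxy-8α-hydroxy-9β-[(3E,7E,11E)-13-(tert-butyldimethylsilyloxy)-4,8,12-trimethyl-1-(phenylsulfonyl)trideca-3,7,11-trienyl]-4,4,8β,10β-tetramethyl-cis-decalin
Product: 31 3,3-ethylenedioxy-8α-hydroxy-9β-[(3E,7E,11E)-13-(tert-butyldimethylsilyloxy)-4,8,12-trimethyltrideca-3,7,11-trienyl]-4,4,8β,10β-tetramethyl-cis-decalin (5β-H)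
Conditions: 6% Na(Hg), Na2HPO4, MeOH–THF, −20 °C
Reagents that add atoms: none
Why: Reductive desulfonylation by electron transfer under buffered conditions; isolated trisubstituted alkenes, ketal and silyl ether are stable, and the sulfone is homoallylic, so no alkene migration is expected.

Step 22
Reactants: 31 3,3-ethylenedioxy-8α-hydroxy-9β-[(3E,7E,11E)-13-(tert-butyldimethylsilyloxy)-4,8,12-trimethyltrideca-3,7,11-trienyl]-4,4,8β,10β-tetramethyl-cis-decalin
Product: 32 8α-hydroxy-9β-[(3E,7E,11E)-13-hydroxy-4,8,12-trimethyltrideca-3,7,11-trienyl]-4,4,8β,10β-tetramethyl-cis-decalin-3-one (5β-H)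
Conditions: 1 M HCl, THF, rt
Reagents that add atoms: water, O
Why: Acid hydrolysis cleaves the dioxolane and the primary silyl ether together; dilute acid at room temperature should leave the tertiary alcohol and the trisubstituted alkenes untouched.

Step 23
Reactants: 32 8α-hydroxy-9β-[(3E,7E,11E)-13-hydroxy-4,8,12-trimethyltrideca-3,7,11-trienyl]-4,4,8β,10β-tetramethyl-cis-decalin-3-one
Product: 33 (2E,6E,10E)-13-[(1R,2R,4aS,8aS)-2-hydroxy-2,5,5,8a-tetramethyl-6-oxodecahydronaphthalen-1-yl]-2,6,10-trimethyltrideca-2,6,10-trien-1-yl acetate
Conditions: Ac2O, pyridine, CH2Cl2, 0 °C → rt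
Reagents that add atoms: acetic anhydride, CC(=O)OC(C)=O
Why: Selective acylation of the primary allylic alcohol; the hindered axial tertiary C8 hydroxyl does not react under these conditions.

## Compound list

1 | 2,4,6-trimethylbenzoic acid | Cc1cc(C)c(C(=O)O)c(C)c1 | starting material
2 | 3-bromo-2,4,6-trimethylbenzoic acid | Cc1cc(C)c(Br)c(C)c1C(=O)O | intermediate
3 | 3-hydroxy-2,4,6-trimethylbenzoic acid | Cc1cc(C)c(O)c(C)c1C(=O)O | intermediate
4 | methyl 3-hydroxy-2,4,6-trimethylbenzoate | COC(=O)c1c(C)cc(C)c(O)c1C | intermediate
5 | lithium 3-(methoxycarbonyl)-2,4,6-trimethylphenoxide | COC(=O)c1c(C)cc(C)c([O-])c1C.[Li+] | intermediate (not isolated)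
6 | methyl 2,4,4,6-tetramethyl-3-oxocyclohexa-1,5-diene-1-carboxylate | COC(=O)C1=C(C)C(=O)C(C)(C)C=C1C | intermediate
7 | phenyl vinyl sulfide | C=CSc1ccccc1 | starting material
8 | rac-methyl 1,3,5,5-tetramethyl-6-oxo-7-(phenylsulfanyl)bicyclo[2.2.2]oct-2-ene-2-carboxylate (isomer mixture) | COC(=O)C1=C(C)C2CC(Sc3ccccc3)C1(C)C(=O)C2(C)C | intermediate
9 | rac-methyl 1,3,5,5-tetramethyl-6-oxobicyclo[2.2.2]oct-2-ene-2-carboxylate | COC(=O)C1=C(C)C2CCC1(C)C(=O)C2(C)C | intermediate
10 | methyl (1R,4S)-1,3,5,5-tetramethyl-6-oxobicyclo[2.2.2]oct-2-ene-2-carboxylate | O=C1C(C)(C)[C@H]2CC[C@]1(C)C(C(=O)OC)=C2C | intermediate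
11 | vinylmagnesium bromide | C=C[Mg]Br | starting material
12 | methyl (1R,4S,6S)-6-ethenyl-6-hydroxy-1,3,5,5-tetramethylbicyclo[2.2.2]oct-2-ene-2-carboxylate | C=C[C@]1(O)C(C)(C)[C@H]2CC[C@]1(C)C(C(=O)OC)=C2C | intermediate (precursor of the key step)
13 | potassium alkoxide of 12 | [K+].C=C[C@]1([O-])C(C)(C)[C@H]2CC[C@]1(C)C(C(=O)OC)=C2C | intermediate (not isolated)
14 | potassium C2=C3 enolate of 15 | [K+].COC(=O)C1[C@@]2(C)CC=C([O-])C(C)(C)[C@H]2CCC=1C | intermediate (not isolated)
15 | methyl (4aS,8aS)-2,5,5,8a-tetramethyl-6-oxo-3,4,4a,5,6,7,8,8a-octahydronaphthalene-1-carboxylate | COC(=O)C1[C@@]2(C)CCC(=O)C(C)(C)[C@H]2CCC=1C | intermediate (product of the key step)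
16 | methyl 3,3-ethylenedioxy-4,4,8,10-tetramethyl-Δ8-octalin-9-carboxylate (5β-H; 10β-CH3) | COC(=O)C1[C@@]2(C)CCC3(OCCO3)C(C)(C)[C@H]2CCC=1C | intermediate
17 | [3,3-ethylenedioxy-4,4,8,10-tetramethyl-Δ8-octalin-9-yl]methanol (5β-H; 10β-CH3) | OCC1[C@@]2(C)CCC3(OCCO3)C(C)(C)[C@H]2CCC=1C | intermediate
18 | 9-(bromomethyl)-3,3-ethylenedioxy-4,4,8,10-tetramethyl-Δ8-octalin (5β-H; 10β-CH3) | BrCC1[C@@]2(C)CCC3(OCCO3)C(C)(C)[C@H]2CCC=1C | intermediate (not isolated)
19 | 3,3-ethylenedioxy-4,4,8,10-tetramethyl-9-[(phenylsulfonyl)methyl]-Δ8-octalin (5β-H; 10β-CH3) | O=S(=O)(CC1[C@@]2(C)CCC3(OCCO3)C(C)(C)[C@H]2CCC=1C)c1ccccc1 | intermediate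
20 | 9β-bromo-3,3-ethylenedioxy-8α-hydroxy-4,4,8β,10β-tetramethyl-9α-[(phenylsulfonyl)methyl]-cis-decalin (5β-H) | O=S(=O)(C[C@@]1(Br)[C@@]2(C)CCC3(OCCO3)C(C)(C)[C@H]2CC[C@@]1(C)O)c1ccccc1 | intermediate (not isolated)
21 | 3,3-ethylenedioxy-8α-hydroxy-4,4,8β,10β-tetramethyl-9-[(phenylsulfonyl)methylidene]-cis-decalin (5β-H; alkene geometry undefined) | O=S(=O)(C=C1[C@@]2(C)CCC3(OCCO3)C(C)(C)[C@H]2CC[C@@]1(C)O)c1ccccc1 | intermediate
22 | 3,3-ethylenedioxy-8α-hydroxy-4,4,8β,10β-tetramethyl-9β-[(phenylsulfonyl)methyl]-cis-decalin (5β-H; 9α-H) | O=S(=O)(C[C@@H]1[C@@]2(C)CCC3(OCCO3)C(C)(C)[C@H]2CC[C@@]1(C)O)c1ccccc1 | intermediate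
23 | (2E,6E)-farnesol | CC(C)=CCC/C(C)=C/CC/C(C)=C/CO | starting material
24 | (2E,6E)-farnesyl acetate | CC(C)=CCC/C(C)=C/CC/C(C)=C/COC(C)=O | intermediate
25 | (2E,6E,10E)-12-hydroxy-3,7,11-trimethyldodeca-2,6,10-trien-1-yl acetate | OC/C(C)=C/CC/C(C)=C/CC/C(C)=C/COC(C)=O | intermediate
26 | (2E,6E,10E)-12-[(tert-butyldimethylsilyl)oxy]-3,7,11-trimethyldodeca-2,6,10-trien-1-yl acetate | CC(C)(C)[Si](C)(C)OC/C(C)=C/CC/C(C)=C/CC/C(C)=C/COC(C)=O | intermediate
27 | (2E,6E,10E)-12-[(tert-butyldimethylsilyl)oxy]-3,7,11-trimethyldodeca-2,6,10-trien-1-ol | CC(C)(C)[Si](C)(C)OC/C(C)=C/CC/C(C)=C/CC/C(C)=C/CO | intermediate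
28 | [(2E,6E,10E)-12-bromo-2,6,10-trimethyldodeca-2,6,10-trien-1-yl]oxy(tert-butyl)dimethylsilane | CC(C)(C)[Si](C)(C)OC/C(C)=C/CC/C(C)=C/CC/C(C)=C/CBr | intermediate
29 | dilithio derivative of 22 (C8 alkoxide; C11 carbanion) | [Li+].[Li+].O=S(=O)([CH-][C@@H]1[C@@]2(C)CCC3(OCCO3)C(C)(C)[C@H]2CC[C@@]1(C)[O-])c1ccccc1 | intermediate (not isolated)
30 | 3,3-ethylenedioxy-8α-hydroxy-9β-[(3E,7E,11E)-13-(tert-butyldimethylsilyloxy)-4,8,12-trimethyl-1-(phenylsulfonyl)trideca-3,7,11-trienyl]-4,4,8β,10β-tetramethyl-cis-decalin (5β-H; C11 epimers) | CC(C)(C)[Si](C)(C)OC/C(C)=C/CC/C(C)=C/CC/C(C)=C/CC([C@@H]1[C@@]2(C)CCC3(OCCO3)C(C)(C)[C@H]2CC[C@@]1(C)O)S(=O)(=O)c1ccccc1 | intermediate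
31 | 3,3-ethylenedioxy-8α-hydroxy-9β-[(3E,7E,11E)-13-(tert-butyldimethylsilyloxy)-4,8,12-trimethyltrideca-3,7,11-trienyl]-4,4,8β,10β-tetramethyl-cis-decalin (5β-H) | CC(C)(C)[Si](C)(C)OC/C(C)=C/CC/C(C)=C/CC/C(C)=C/CC[C@@H]1[C@@]2(C)CCC3(OCCO3)C(C)(C)[C@H]2CC[C@@]1(C)O | intermediate
32 | 8α-hydroxy-9β-[(3E,7E,11E)-13-hydroxy-4,8,12-trimethyltrideca-3,7,11-trienyl]-4,4,8β,10β-tetramethyl-cis-decalin-3-one (5β-H) | OC/C(C)=C/CC/C(C)=C/CC/C(C)=C/CC[C@@H]1[C@@]2(C)CCC(=O)C(C)(C)[C@H]2CC[C@@]1(C)O | intermediate
33 | (2E,6E,10E)-13-[(1R,2R,4aS,8aS)-2-hydroxy-2,5,5,8a-tetramethyl-6-oxodecahydronaphthalen-1-yl]-2,6,10-trimethyltrideca-2,6,10-trien-1-yl acetate | CC(=O)OC/C(C)=C/CC/C(C)=C/CC/C(C)=C/CC[C@@H]1[C@@]2(C)CCC(=O)C(C)(C)[C@H]2CC[C@@]1(C)O | target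

## Step count and least certain steps

Total: 23 steps, counting the chromatographic resolution. Longest linear sequence: 18 steps (steps 1–14 and 20–23). The chain fragment takes 5 steps (15–19).

Step 9 (key step). What may go wrong is heterolytic cleavage of the C3–C8 bond of alkoxide 13 to an enone and an ester-substituted allyl anion, which would recombine without regiocontrol or lose the vinyl ketone. Excess base could also deprotonate the product at its γ position and move the double bond. The cause is that the oxyanion which accelerates the [3,3] shift also lowers the barrier to fragmentation. Fallback, the neutral thermal variant: starting from 12, silylation (TMSOTf, 2,6-lutidine) would give the trimethylsilyl ether F1. Heating in a sealed tube (o-dichlorobenzene, about 220 °C) should bring about the concerted siloxy-Cope rearrangement through the same boat array to the silyl enol ether F2. Mild hydrolysis (aq. HCl, THF) comes back to the route at 15.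

Step 13. What may go wrong is slow entry of water at C8 from the concave face, so that opening at C9, attack of water on a minor α-bromonium ion from the β side, or allylic bromination compete; the trajectory to C8 on the α side passes close to axial C1. Fallback, reagent control in place of anti addition: starting from 17, Sharpless asymmetric epoxidation [Ti(Oi-Pr)4, D-(−)-diethyl tartrate, t-BuOOH, 4 Å molecular sieves, −20 °C] lets the tartrate and not the substrate choose the α face and would give the 8α,9α-epoxy alcohol F3. Thioether formation (PhSSPh, n-Bu3P) leads to the epoxy sulfide F4, and oxidation at sulfur [H2O2, (NH4)6Mo7O24] to the epoxy sulfone F5. DBU then opens the epoxide by β-elimination from the sulfonyl-activated C11 and comes back at 21. The weakness of this fallback is that the titanium complex must itself work on the concave face.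

Step 14. What may go wrong is failure of the iridium centre to engage an electron-poor trisubstituted alkene flanked by two quaternary carbons, with no conversion or slow undirected reduction after catalyst deactivation. Fallback, alkoxide-directed hydride delivery in place of catalytic hydrogenation: starting from 21, LiAlH4 (THF, 0 °C → rt) first forms the C8 alkoxyaluminate, which can pass hydride intramolecularly to C9, the β carbon of the vinyl sulfone, on the α face. Protonation of the α-sulfonyl carbanion on work-up comes back at 22. No new compound is involved.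

Step 4. What may go wrong is O-methylation and para (C6) C-methylation outrunning ortho C-methylation, since the phenoxide is an ambident nucleophile and all three ring positions carry methyl groups. Fallback, an ortho-specific [2,3] sigmatropic alkylation: starting from 4, the Corey–Kim reagent (Me2S, N-chlorosuccinimide, CH2Cl2, −25 °C; then Et3N) would give an aryloxysulfonium ylide that can deliver its CH2SMe group only to an ortho carbon. The product is methyl 2,4,6-trimethyl-4-[(methylsulfanyl)methyl]-3-oxocyclohexa-1,5-diene-1-carboxylate F6. Cycloaddition with 7 as in step 5 would give the bis-sulfide adduct F7, and Raney Ni hydrogenolysis of both C–S bonds (CH2SMe becomes CH3) comes back at 9.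

Step 5. What may go wrong is slow cycloaddition at the fully substituted diene terminus (C2 of 6), so that thermal decomposition of the dienone or polymerisation of the vinyl sulfide takes over. Fallback, the parent 2π component: starting from 6, ethylene itself (60 bar, toluene, 170 °C, autoclave) would give 9 directly and make step 6 unnecessary. No new compound is involved.

## Further compounds

F1 | step 9 | methyl (1R,4S,6S)-6-ethenyl-1,3,5,5-tetramethyl-6-[(trimethylsilyl)oxy]bicyclo[2.2.2]oct-2-ene-2-carboxylate | C=C[C@]1(O[Si](C)(C)C)C(C)(C)[C@H]2CC[C@]1(C)C(C(=O)OC)=C2C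
F2 | step 9 | trimethylsilyl enol ether (C2=C3) of 15 | COC(=O)C1[C@@]2(C)CC=C(O[Si](C)(C)C)C(C)(C)[C@H]2CCC=1C
F3 | step 13 | [8α,9α-epoxy-3,3-ethylenedioxy-4,4,8β,10β-tetramethyl-cis-decalin-9-yl]methanol (5β-H) | OC[C@]14[C@@]2(C)CCC3(OCCO3)C(C)(C)[C@H]2CC[C@@]1(C)O4
F4 | step 13 | 8α,9α-epoxy-3,3-ethylenedioxy-4,4,8β,10β-tetramethyl-9β-[(phenylsulfanyl)methyl]-cis-decalin (5β-H) | S(C[C@]14[C@@]2(C)CCC3(OCCO3)C(C)(C)[C@H]2CC[C@@]1(C)O4)c1ccccc1
F5 | step 13 | 8α,9α-epoxy-3,3-ethylenedioxy-4,4,8β,10β-tetramethyl-9β-[(phenylsulfonyl)methyl]-cis-decalin (5β-H) | O=S(=O)(C[C@]14[C@@]2(C)CCC3(OCCO3)C(C)(C)[C@H]2CC[C@@]1(C)O4)c1ccccc1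
F0 | step 14 | none | none
F6 | step 4 | rac-methyl 2,4,6-trimethyl-4-[(methylsulfanyl)methyl]-3-oxocyclohexa-1,5-diene-1-carboxylate | COC(=O)C1=C(C)C(=O)C(C)(CSC)C=C1C
F7 | step 4 | rac-methyl 1,3,5-trimethyl-5-[(methylsulfanyl)methyl]-6-oxo-7-(phenylsulfanyl)bicyclo[2.2.2]oct-2-ene-2-carboxylate (isomer mixture) | COC(=O)C1=C(C)C2CC(Sc3ccccc3)C1(C)C(=O)C2(C)CSC
F0 | step 5 | none | none
A1 | alternative 1 | 6,6-dimethyl-1,4-dioxaspiro[4.5]dec-7-ene-8-carbaldehyde (ring A enal) | O=CC1=CC(C)(C)C2(OCCO2)CC1
A2 | alternative 1 | tert-butyl{[(3E)-4-methylhexa-3,5-dien-1-yl]oxy}dimethylsilane | C=C/C(C)=C/CCO[Si](C)(C)C(C)(C)C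
A3 | alternative 1 | 9β-[2-(tert-butyldimethylsilyloxy)ethyl]-3,3-ethylenedioxy-10β-formyl-4,4,8-trimethyl-Δ7-octalin (5β-H; cis-fused) | CC(C)(C)[Si](C)(C)OCC[C@@H]1[C@@]2(C=O)CCC3(OCCO3)C(C)(C)[C@H]2CC=C1C
A4 | alternative 2 | (2E,4E,10Z)-6,6,10-trimethyl-7,12-dioxododeca-2,4,10-trien-2-yl acetate | O=C/C=C(/C)CCC(=O)C(C)(C)/C=C/C=C(\C)OC(C)=O
A5 | alternative 2 | 8α-acetoxy-9β-formyl-4,4,8β,10β-tetramethyl-Δ6-octalin-3-one (5β-H; cis-fused) | O=C[C@@H]1[C@@]2(C)CCC(=O)C(C)(C)[C@H]2C=C[C@@]1(C)OC(C)=O
A6 | alternative 3 | 3α-(tert-butyldimethylsilyloxy)-4,4-dimethyl-Δ9(10)-octalin-8-one (5β-H) | O=C1C=C2CC[C@@H](O[Si](C)(C)C(C)(C)C)C(C)(C)[C@H]2CC1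
A7 | alternative 3 | 9β-allyl-3α-(tert-butyldimethylsilyloxy)-4,4,10β-trimethyl-cis-decalin-8-one (5β-H) | C=CC[C@@H]1[C@@]2(C)CC[C@@H](O[Si](C)(C)C(C)(C)C)C(C)(C)[C@H]2CCC1=O
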